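**Strategy.** Everything rests on cutting O1–C2 and C3=C4 of the acetyl-bearing chromene (ring A), once its CMe2 carbon is traced back to a lactone carbonyl. The atoms O5′, C5′, C6′ (primed = dimethoxychromene unit), the CHMe carbon, C3 and C2 are then recognised as a latent 4-methyl-3,4-dihydrocoumarin ring, in which the only stereocentre is installed by asymmetric conjugate reduction. In one operation the key step moves that acyl group onto a salicylaldehyde oxygen and condenses the ester α-carbon with the formyl group, closing the coumarin of ring A and unmasking the 5′-phenol. Its precursors are the (S)-dihydropyranocoumarin 7 and the mono-MOM salicylaldehyde 10.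

Key step: step 7

Assumption: (R)-DTBM-SEGPHOS is taken to deliver hydride to the face of C4 that gives (4S)-7, by analogy with Z-configured β-aryl enoates; if this substrate shows the opposite sense, the (S)-ligand is used with nothing else changed.

Remark: the methine keeps one spatial arrangement throughout. It is S in 7, 11, 12 and 15–19 and R in 13 and 14 only because the coumarin C3 outranks the aryl group in the CIP ranking.

Remark: any linear pyranocoumarin formed in step 3 need not be lost. Carried through steps 4, 7 and 8 it should give the same compound 14, because lactone opening and O-methylation make the two oxygens flanking C6′ equivalent.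

Step 1
Reactants: 1 5,7-dihydroxy-4-methylcoumarin; 2 3-chloro-3-methylbut-1-yne
Product: 3 5-hydroxy-4-methyl-7-[(2-methylbut-3-yn-2-yl)oxy]-2H-chromen-2-one
Conditions: 2 (1.3 equiv), DBU (1.3 equiv), CuCl2 (1 mol %), MeCN–DMF, 0 → 23 °C
Reagents that add atoms: none
Why: Copper-catalysed propargylic O-alkylation (Williamson-type etherification through a copper-activated propargyl electrophile); one equivalent of base should ionise only the 7-OH, which is more acidic and not peri to the 4-methyl group.

Step 2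
Reactants: 3 5-hydroxy-4-methyl-7-[(2-methylbut-3-yn-2-yl)oxy]-2H-chromen-2-one
Product: 4 5-methoxy-4-methyl-7-[(2-methylbut-3-yn-2-yl)oxy]-2H-chromen-2-one
Conditions: MeI, K2CO3, acetone, 56 °C
Reagents that add atoms: iodomethane (MeI), CI
Why: Williamson O-methylation of the remaining peri-hindered phenol; lactone and terminal alkyne are inert to carbonate in acetone.

Step 3
Reactants: 4 5-methoxy-4-methyl-7-[(2-methylbut-3-yn-2-yl)oxy]-2H-chromen-2-one
Product: 6 5-methoxy-4,8,8-trimethyl-2H,8H-pyrano[2,3-f]chromen-2-one, via allenylphenol 5 (not isolated)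
Conditions: PhNEt2, 190 °C
Reagents that add atoms: none
Why: Aryl propargyl ether Claisen rearrangement to allenylphenol 5, then [1,5]-hydrogen shift and oxa-6π electrocyclisation; the C7–C8 bond of a 7-oxycoumarin has the higher double-bond character, so the shift should go to C8 and give the angular pyran.

Step 4
Reactants: 6 5-methoxy-4,8,8-trimethyl-2H,8H-pyrano[2,3-f]chromen-2-one
Product: 7 (4S)-5-methoxy-4,8,8-trimethyl-3,4-dihydro-2H,8H-pyrano[2,3-f]chromen-2-one
Conditions: Cu(OAc)2·H2O (3 mol %), (R)-DTBM-SEGPHOS (3.3 mol %), (EtO)2MeSiH (1.5 equiv), t-BuOH (1.5 equiv), toluene, 0 → 23 °C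
Reagents that add atoms: none
Why: Copper hydride asymmetric conjugate reduction (1,4-hydrosilylation) of a β,β-disubstituted unsaturated lactone; the chiral bisphosphine–CuH should deliver hydride to one face of C4 and so set the (S) centre, while the unactivated chromene alkene should not compete.

Step 5
Reactants: 8 2,4,6-trihydroxybenzaldehyde
Product: 9 2,6-dihydroxy-4-methoxybenzaldehyde
Conditions: MeI (1.05 equiv), KHCO3, DMF, 40 °C
Reagents that add atoms: iodomethane (MeI), CI
Why: Williamson methylation under bicarbonate control; the 4-OH is the most acidic hydroxyl and is not engaged in the hydrogen bond to the formyl group, so it should react first.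

Step 6
Reactants: 9 2,6-dihydroxy-4-methoxybenzaldehyde
Product: 10 2-hydroxy-4-methoxy-6-(methoxymethoxy)benzaldehyde
Conditions: MOMCl (1.1 equiv), i-Pr2NEt, CH2Cl2, 0 °C
Reagents that add atoms: chloromethyl methyl ether (MOMCl), COCCl
Why: O-alkylation with a chloromethyl ether should stop after one MOM group, because the second hydroxyl is then locked in the hydrogen bond to the aldehyde; 9 is symmetric, so one product results.

Step 7
Reactants: 7 (4S)-5-methoxy-4,8,8-trimethyl-3,4-dihydro-2H,8H-pyrano[2,3-f]chromen-2-one; 10 2-hydroxy-4-methoxy-6-(methoxymethoxy)benzaldehyde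
Product: 13 3-[(1R)-1-(5-hydroxy-7-methoxy-2,2-dimethyl-2H-chromen-6-yl)ethyl]-7-methoxy-5-(methoxymethoxy)-2H-chromen-2-one, via 2-formylaryl ester 11 (not isolated), via aldol lactone 12 (not isolated)
Conditions: Cs2CO3 (0.3 equiv), 4 Å molecular sieves, DMF, 80 °C; aq. NH4Cl
Reagents that add atoms: none
Why: The phenoxide of 10 opens lactone 7 by reversible transacylation to the 2-formylaryl ester 11, whose ester enolate adds to the adjacent formyl group to give aldol 12, and E1cB loss of water then delivers coumarin 13 irreversibly and pulls both equilibria forward. The closest known reaction type is the base-mediated condensation of salicylaldehydes with lactones that ends in translactonisation to a 3-substituted coumarin, an intramolecular Perkin-type aldol of an O-acylated salicylaldehyde. The pyranone ring closes by a 6-(enolendo)-exo-trig aldol addition. No stereocentre is created; the existing methine lies β to the carbonyl, is never enolised, and changes its descriptor from S to R only because C3 of the new coumarin outranks the aryl group. The step needs regioselective O-acylation and a single enolisable site: 10 offers one free hydroxyl (the other is a MOM ether) and no α-hydrogen, so only the ester CH2 can condense, while catalytic mild base and molecular sieves should suppress lactone hydrolysis and deprotonation of the allylic methine of 13.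

Step 8
Reactants: 13 3-[(1R)-1-(5-hydroxy-7-methoxy-2,2-dimethyl-2H-chromen-6-yl)ethyl]-7-methoxy-5-(methoxymethoxy)-2H-chromen-2-one
Product: 14 3-[(1R)-1-(5,7-dimethoxy-2,2-dimethyl-2H-chromen-6-yl)ethyl]-7-methoxy-5-(methoxymethoxy)-2H-chromen-2-one
Conditions: MeI, K2CO3, DMF, 40 °C
Reagents that add atoms: iodomethane (MeI), CI
Why: Williamson methylation of the released 5′-phenoxide; dry carbonate does not open the coumarin, and any reversible oxa-Michael adduct of the phenol at C4 should be drained through the phenoxide.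

Step 9
Reactants: 14 3-[(1R)-1-(5,7-dimethoxy-2,2-dimethyl-2H-chromen-6-yl)ethyl]-7-methoxy-5-(methoxymethoxy)-2H-chromen-2-one
Product: 16 6-{(1S)-1-[7-methoxy-5-(methoxymethoxy)-2,2-dimethyl-2H-chromen-3-yl]ethyl}-5,7-dimethoxy-2,2-dimethyl-2H-chromene, via Z-allylic diol 15 (not isolated)
Conditions: MeLi (4 equiv), THF, −78 → 0 °C; then AcOH (excess), 23 → 45 °C, same flask
Reagents that add atoms: methyllithium (MeLi), [Li]C
Why: Double 1,2-addition of MeLi to the aryl lactone (acyl substitution, then ketone addition) should give the Z-allylic tertiary alcohol 15, and acid-promoted cyclodehydration through the stabilised tertiary allylic cation closes the 2,2-dimethylpyran; this is the established coumarin-to-2,2-dimethylchromene conversion, and the MOM ether tolerates both MeLi and acetic acid.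

Step 10
Reactants: 16 6-{(1S)-1-[7-methoxy-5-(methoxymethoxy)-2,2-dimethyl-2H-chromen-3-yl]ethyl}-5,7-dimethoxy-2,2-dimethyl-2H-chromene
Product: 18 1-{3-[(1S)-1-(5,7-dimethoxy-2,2-dimethyl-2H-chromen-6-yl)ethyl]-7-methoxy-5-(methoxymethoxy)-2,2-dimethyl-2H-chromen-6-yl}ethan-1-one, via 6-lithiochromene 17 (not isolated)
Conditions: n-BuLi (1.3 equiv), THF, −20 → 0 °C; then MeC(O)N(OMe)Me, −78 → 0 °C; aq. NH4Cl
Reagents that add atoms: N-methoxy-N-methylacetamide, CC(=O)N(C)OC; n-butyllithium (n-BuLi), [Li]CCCC (supplies the lithium of 17 only)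
Why: Directed ortho-metalation; C6 is the only position flanked by the strongly coordinating MOM ether and a methoxy group, so deprotonation should occur there, and the N-methoxy-N-methylamide stops at the ketone through its chelated tetrahedral intermediate.

Step 11
Reactants: 18 1-{3-[(1S)-1-(5,7-dimethoxy-2,2-dimethyl-2H-chromen-6-yl)ethyl]-7-methoxy-5-(methoxymethoxy)-2,2-dimethyl-2H-chromen-6-yl}ethan-1-one
Product: 19 1-{3-[(1S)-1-(5,7-dimethoxy-2,2-dimethyl-2H-chromen-6-yl)ethyl]-5-hydroxy-7-methoxy-2,2-dimethyl-2H-chromen-6-yl}ethan-1-one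
Conditions: HCl (0.5 M in MeOH), THF, 23 °C
Reagents that add atoms: none
Why: Acid-catalysed acetal exchange (methanolysis) of the aryl MOM ether; the ortho acetyl group stabilises the released phenol by hydrogen bonding, so conditions mild enough for the two acid-sensitive chromene alkenes should suffice.

**Compound list**

1 | 5,7-dihydroxy-4-methylcoumarin | CC1=CC(=O)Oc2cc(O)cc(O)c12 | starting material
2 | 3-chloro-3-methylbut-1-yne | CC(C)(Cl)C#C | starting material
3 | 5-hydroxy-4-methyl-7-[(2-methylbut-3-yn-2-yl)oxy]-2H-chromen-2-one | CC1=CC(=O)Oc2cc(OC(C)(C)C#C)cc(O)c12 | intermediate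
4 | 5-methoxy-4-methyl-7-[(2-methylbut-3-yn-2-yl)oxy]-2H-chromen-2-one | CC1=CC(=O)Oc2cc(OC(C)(C)C#C)cc(OC)c12 | intermediate
5 | 7-hydroxy-5-methoxy-4-methyl-8-(3-methylbuta-1,2-dien-1-yl)-2H-chromen-2-one | CC1=CC(=O)Oc2c(C=C=C(C)C)c(O)cc(OC)c12 | intermediate
6 | 5-methoxy-4,8,8-trimethyl-2H,8H-pyrano[2,3-f]chromen-2-one | CC1=CC(=O)Oc2c1c(OC)cc1c2C=CC(C)(C)O1 | intermediate
7 | (4S)-5-methoxy-4,8,8-trimethyl-3,4-dihydro-2H,8H-pyrano[2,3-f]chromen-2-one | C[C@H]1CC(=O)Oc2c1c(OC)cc1c2C=CC(C)(C)O1 | intermediate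
8 | 2,4,6-trihydroxybenzaldehyde | O=Cc1c(O)cc(O)cc1O | starting material
9 | 2,6-dihydroxy-4-methoxybenzaldehyde | O=Cc1c(O)cc(OC)cc1O | intermediate
10 | 2-hydroxy-4-methoxy-6-(methoxymethoxy)benzaldehyde | O=Cc1c(O)cc(OC)cc1OCOC | intermediate
11 | 2-formyl-5-methoxy-3-(methoxymethoxy)phenyl (3S)-3-(5-hydroxy-7-methoxy-2,2-dimethyl-2H-chromen-6-yl)butanoate | O=Cc1c(OC(=O)C[C@H](C)c2c(OC)cc3c(c2O)C=CC(C)(C)O3)cc(OC)cc1OCOC | intermediate
12 | 4-hydroxy-3-[(1S)-1-(5-hydroxy-7-methoxy-2,2-dimethyl-2H-chromen-6-yl)ethyl]-7-methoxy-5-(methoxymethoxy)chroman-2-one (transient C3 and C4 centres undefined) | COc1cc2c(c(OCOC)c1)C(O)C([C@H](C)c1c(OC)cc3c(c1O)C=CC(C)(C)O3)C(=O)O2 | intermediate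
13 | 3-[(1R)-1-(5-hydroxy-7-methoxy-2,2-dimethyl-2H-chromen-6-yl)ethyl]-7-methoxy-5-(methoxymethoxy)-2H-chromen-2-one | COc1cc2c(c(OCOC)c1)C=C([C@H](C)c1c(OC)cc3c(c1O)C=CC(C)(C)O3)C(=O)O2 | intermediate
14 | 3-[(1R)-1-(5,7-dimethoxy-2,2-dimethyl-2H-chromen-6-yl)ethyl]-7-methoxy-5-(methoxymethoxy)-2H-chromen-2-one | COc1cc2c(c(OCOC)c1)C=C([C@H](C)c1c(OC)cc3c(c1OC)C=CC(C)(C)O3)C(=O)O2 | intermediate
15 | 2-[(1Z,3S)-3-(5,7-dimethoxy-2,2-dimethyl-2H-chromen-6-yl)-2-(2-hydroxypropan-2-yl)but-1-en-1-yl]-5-methoxy-3-(methoxymethoxy)phenol | COc1cc(O)c(/C=C(/[C@H](C)c2c(OC)cc3c(c2OC)C=CC(C)(C)O3)C(C)(C)O)c(OCOC)c1 | intermediate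
16 | 6-{(1S)-1-[7-methoxy-5-(methoxymethoxy)-2,2-dimethyl-2H-chromen-3-yl]ethyl}-5,7-dimethoxy-2,2-dimethyl-2H-chromene | COc1cc2c(c(OCOC)c1)C=C([C@H](C)c1c(OC)cc3c(c1OC)C=CC(C)(C)O3)C(C)(C)O2 | intermediate
17 | {3-[(1S)-1-(5,7-dimethoxy-2,2-dimethyl-2H-chromen-6-yl)ethyl]-7-methoxy-5-(methoxymethoxy)-2,2-dimethyl-2H-chromen-6-yl}lithium | COc1cc2c(c(OCOC)c1[Li])C=C([C@H](C)c1c(OC)cc3c(c1OC)C=CC(C)(C)O3)C(C)(C)O2 | intermediate
18 | 1-{3-[(1S)-1-(5,7-dimethoxy-2,2-dimethyl-2H-chromen-6-yl)ethyl]-7-methoxy-5-(methoxymethoxy)-2,2-dimethyl-2H-chromen-6-yl}ethan-1-one | COc1cc2c(c(OCOC)c1C(C)=O)C=C([C@H](C)c1c(OC)cc3c(c1OC)C=CC(C)(C)O3)C(C)(C)O2 | intermediate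
19 | 1-{3-[(1S)-1-(5,7-dimethoxy-2,2-dimethyl-2H-chromen-6-yl)ethyl]-5-hydroxy-7-methoxy-2,2-dimethyl-2H-chromen-6-yl}ethan-1-one (CNP0303487.1) | COc1cc2c(c(O)c1C(C)=O)C=C([C@H](C)c1c(OC)cc3c(c1OC)C=CC(C)(C)O3)C(C)(C)O2 | target

**Totals.** Total step count: 11. Longest linear sequence: 9 steps (steps 1–4 and 7–11); the aldehyde branch (steps 5 and 6) joins at step 7.

**Steps most likely to fail**

Step 7. The transacylation equilibrium lies on the side of the lactone and the aryl-ester enolate is present only in low concentration, so the condensation may stall. Released water may also hydrolyse the lactone, and long heating with base may erode enantiopurity by reversible deprotonation of the allylic methine. The fallback makes the 2-formylaryl ester deliberately and sets out from 7. K2CO3 and MeI in MeOH–acetone at 50 °C should open the lactone and methylate the phenoxide in the same flask, giving methyl (3S)-3-(5,7-dimethoxy-2,2-dimethyl-2H-chromen-6-yl)butanoate F1. LiOH in THF–water then gives (3S)-3-(5,7-dimethoxy-2,2-dimethyl-2H-chromen-6-yl)butanoic acid F2. Carbodiimide coupling (EDC·HCl, DMAP, CH2Cl2) with aldehyde 10 gives 2-formyl-5-methoxy-3-(methoxymethoxy)phenyl (3S)-3-(5,7-dimethoxy-2,2-dimethyl-2H-chromen-6-yl)butanoate F3. Intramolecular aldol condensation of this ester (DBU, MeCN, 70 °C) can no longer revert to a lactone and should close the coumarin. The route is rejoined at 14, with the methylation of step 8 already done.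

Step 10. Metalation may occur at C8 or C8′, each also flanked by two oxygens, or at the benzylic methine with loss of configuration. Acyl transfer to the di-ortho-substituted aryllithium may also be slow enough for the amide to be enolised instead. The fallback avoids strong base and sets out from 16. Careful acid methanolysis (HCl in MeOH–THF, 40 °C; this ether lacks ortho-acyl assistance) should give 3-[(1S)-1-(5,7-dimethoxy-2,2-dimethyl-2H-chromen-6-yl)ethyl]-7-methoxy-2,2-dimethyl-2H-chromen-5-ol F4. Magnesium-mediated ortho-formylation (MgCl2, Et3N, paraformaldehyde, MeCN, 80 °C) is directed by the phenoxide to C6, its only free ortho position, and should give 3-[(1S)-1-(5,7-dimethoxy-2,2-dimethyl-2H-chromen-6-yl)ethyl]-5-hydroxy-7-methoxy-2,2-dimethyl-2H-chromene-6-carbaldehyde F5. MeMgBr (2.5 equiv, THF, 0 °C) then gives 3-[(1S)-1-(5,7-dimethoxy-2,2-dimethyl-2H-chromen-6-yl)ethyl]-6-(1-hydroxyethyl)-7-methoxy-2,2-dimethyl-2H-chromen-5-ol F6 as an inconsequential mixture of carbinol epimers. Oxidation with MnO2 in CH2Cl2 rejoins the route at 19.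

Step 4. Hydride transfer to C4 may be slow because of the peri methoxy group, facial selectivity may be insufficient, or the copper enolate may fragment to ring-opened material. The fallback gives up catalytic control and sets out from 6. Dissolving-metal conjugate reduction (Mg, MeOH, 23 °C) with concomitant methanolysis should give racemic methyl 3-(5-hydroxy-7-methoxy-2,2-dimethyl-2H-chromen-6-yl)butanoate F7. Re-lactonisation (PPTS, toluene, 80 °C) gives racemic 5-methoxy-4,8,8-trimethyl-3,4-dihydro-2H,8H-pyrano[2,3-f]chromen-2-one F8. The enantiomers are separated by preparative chromatography on a cellulose carbamate chiral stationary phase, and the (4S) enantiomer rejoins the route at 7.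

**Further compounds**

F1 | step 7 | methyl (3S)-3-(5,7-dimethoxy-2,2-dimethyl-2H-chromen-6-yl)butanoate | COC(=O)C[C@H](C)c1c(OC)cc2c(c1OC)C=CC(C)(C)O2
F2 | step 7 | (3S)-3-(5,7-dimethoxy-2,2-dimethyl-2H-chromen-6-yl)butanoic acid | OC(=O)C[C@H](C)c1c(OC)cc2c(c1OC)C=CC(C)(C)O2
F3 | step 7 | 2-formyl-5-methoxy-3-(methoxymethoxy)phenyl (3S)-3-(5,7-dimethoxy-2,2-dimethyl-2H-chromen-6-yl)butanoate | O=Cc1c(OC(=O)C[C@H](C)c2c(OC)cc3c(c2OC)C=CC(C)(C)O3)cc(OC)cc1OCOC
F4 | step 10 | 3-[(1S)-1-(5,7-dimethoxy-2,2-dimethyl-2H-chromen-6-yl)ethyl]-7-methoxy-2,2-dimethyl-2H-chromen-5-ol | COc1cc2c(c(O)c1)C=C([C@H](C)c1c(OC)cc3c(c1OC)C=CC(C)(C)O3)C(C)(C)O2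
F5 | step 10 | 3-[(1S)-1-(5,7-dimethoxy-2,2-dimethyl-2H-chromen-6-yl)ethyl]-5-hydroxy-7-methoxy-2,2-dimethyl-2H-chromene-6-carbaldehyde | COc1cc2c(c(O)c1C=O)C=C([C@H](C)c1c(OC)cc3c(c1OC)C=CC(C)(C)O3)C(C)(C)O2
F6 | step 10 | 3-[(1S)-1-(5,7-dimethoxy-2,2-dimethyl-2H-chromen-6-yl)ethyl]-6-(1-hydroxyethyl)-7-methoxy-2,2-dimethyl-2H-chromen-5-ol (carbinol epimers) | COc1cc2c(c(O)c1C(C)O)C=C([C@H](C)c1c(OC)cc3c(c1OC)C=CC(C)(C)O3)C(C)(C)O2
F7 | step 4 | racemic methyl 3-(5-hydroxy-7-methoxy-2,2-dimethyl-2H-chromen-6-yl)butanoate | COC(=O)CC(C)c1c(OC)cc2OC(C)(C)C=Cc2c1O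
F8 | step 4 | racemic 5-methoxy-4,8,8-trimethyl-3,4-dihydro-2H,8H-pyrano[2,3-f]chromen-2-one | CC1CC(=O)Oc2c1c(OC)cc1c2C=CC(C)(C)O1
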